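A small charge of free catalyst, 10 mol% of the starting material in this flask, is easily dented: the stray impurity equals 10.8% of that catalyst charge.

| setting | birch | alder | larch | flask |
|---|---|---|---|---|
| starting material | 0.12 M | 0.18 M | 0.083 M | 0.083 M |
| second substrate | 1 equiv | 1 equiv | 1 equiv | 1.00 equiv |
| coupling partner | 2 equiv | 2 equiv | 2 equiv | 2.00 equiv |
| protic impurity | 1.66 mM | 1.66 mM | 1.66 mM | 1.66 mM |
| free catalyst | 10 mol% | 10 mol% | 20 mol% | 10 mol% |
| stray impurity | 0.90 mM | 0.90 mM | 0.90 mM | 0.90 mM |
| remark | run made earlier | run made earlier | run made earlier |  |

| run | time / min | target / % | starting material / % |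
|---|---|---|---|
| birch | 0.833 | 17 | 77 |
| birch | 2.00 | 29 | 62 |
| birch | 4.00 | 50 | 41 |
| birch | 6.00 | 64 | 28 |
| alder | 1.50 | 33 | 58 |
| alder | 3.00 | 53 | 40 |
| alder | 5.00 | 71 | 21 |
| alder | 6.00 | 76 | 15 |
| larch | 0.500 | 12 | 76 |
| larch | 1.00 | 22 | 63 |
| larch | 2.50 | 44 | 42 |
| larch | 6.00 | 71 | 13 |

(each reading ± 1.5 percentage points)

- apparent order in free catalyst when 50% of the starting material are converted (percent change of the rate of making target for one percent more free catalyst charged)

- the numbers in the tables scatter with a standard deviation of 1.5 percentage points
- steps under discussion: starting material + free catalyst <-> catalyst intermediate A; coupling partner + catalyst intermediate A -> free catalyst + target; second substrate + free catalyst <-> catalyst intermediate B; coupling partner + catalyst intermediate B -> free catalyst + second product; free catalyst + stray impurity -> spent catalyst; second substrate + protic impurity -> quenched substrate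
- what is bound to the catalyst counts as converted

We take each stray impurity to spend one free catalyst, so 89.2% of the charge stays live. Extra catalyst adds to the live part undiminished, so one percent more charge gives more than one percent more live catalyst; we call this gain the poison order, the catalyst charged over the live catalyst: 1.12.

The larch run then shows how much live catalyst is bound. Bound material counts as converted, and starting material lost exceeds target there by 14.3% of the charge on average. Read as catalyst intermediate A, the resting state, this gap puts 75.3% of the live catalyst of larch there, a reading with its scatter.

We carry that share to this flask, which by our reckoning puts 6.72% of the starting material in catalyst intermediate A. At 50% conversion in this flask we therefore expect target near 43.3%. Starting material held in catalyst intermediate A has taken no coupling partner, and that share grows with the catalyst charged. If second substrate has gone as far as starting material, 1.07 equivalents of coupling partner remain. The order then gains 0.0706, giving 1.19.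

The weak link is that second substrate, which no run reads. Reckoned with its full 1.00 equiv used, 0.567 equivalents remain and the order is 1.25. We commit to the lower figure and keep the higher as the upper edge of our reckoning.

The forecast reads 1.18, noting that at fixed conversion “slightly less target has formed and less partner is consumed”.

The flask gives 1.2.

    starting material + free catalyst ⇌ catalyst intermediate A (K = 580 M⁻¹, k = 2.20 M⁻¹ s⁻¹)
    coupling partner + catalyst intermediate A → free catalyst + target (k = 0.200 M⁻¹ s⁻¹)
    second substrate + free catalyst ⇌ catalyst intermediate B (K = 5.30 M⁻¹, k = 5.80 M⁻¹ s⁻¹)
    coupling partner + catalyst intermediate B → free catalyst + second product (k = 13.0 M⁻¹ s⁻¹)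
    free catalyst + stray impurity → spent catalyst (k = 2200 M⁻¹ s⁻¹)
    second substrate + protic impurity → quenched substrate (k = 110 M⁻¹ s⁻¹)

At 5.00 min, spent catalyst in this flask stands at 10.8% of the catalyst charged. The poison order serves again for twice the catalyst charge of this flask: we reckon live catalyst to grow by the poison order plus one, a factor of 2.12. The rate of making target in this flask at 50% conversion, with twice the free catalyst, grows by a factor of 2.29.

(Readings and results stem from a simulated flask for an exercise, noise included.)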